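**Strategy**

- The retrosynthesis first removes four MOM ethers, then cuts ring C at C4–C4a, O1–C8a and O1–C2. This leads back to a ring-A aryne (C4a≡C8a) and a ring-B arylpropiolic acid that already holds C2, C3 and C4.
- Enabling feature: C4a and C8a are adjacent ring-A carbons that carry the C4 carbonyl and O1, and they lie between the C5 oxygen and the C8 prenyl group. An aryne across these two carbons is polarised by the C5 oxygen, so the acid oxygen should bond to C8a.
- Forward, ring A: phloroglucinol is protected, then two carbamate-directed ortho metalations bring in silicon and the prenyl group, and the carbamate is exchanged for a triflate. Ring B: 3-bromo-4,5-dihydroxybenzaldehyde is protected, prenylated by cross-coupling and homologated to the propiolic acid.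
- Both benzene rings are bought. Ring C is the only ring formed, in the step that joins the fragments; global MOM removal ends the route.
- Stereochemistry: the target has no stereocentre and both alkenes end in two identical methyl groups, so nothing has to be controlled.

Key step: step 11

Remark: flavone numbering is used (O1, C2 to C8a, primed positions on ring B); prenyl means 3-methylbut-2-en-1-yl. Compounds 12 and 14 are assumed to be commercially available.

**Route**

Step 1
Reactants: 1 phloroglucinol
Product: 2 3,5-bis(methoxymethoxy)phenol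
Conditions: MOMCl (2.0 equiv), i-Pr2NEt, DMF, 0 °C to rt
Reagents that add atoms: chloromethyl methyl ether, COCCl
Why: Williamson-type O-alkylation (MOM protection); the three hydroxyls of 1 are equivalent, so two equivalents of MOMCl should give the bis-ether as the main statistical product, separable by chromatography from the mono- and tris-ethers.

Step 2
Reactants: 2 3,5-bis(methoxymethoxy)phenol
Product: 3 3,5-bis(methoxymethoxy)phenyl N,N-diethylcarbamate
Conditions: NaH, THF, 0 °C; Et2NCOCl, 0 °C to rt
Reagents that add atoms: N,N-diethylcarbamoyl chloride, CCN(CC)C(=O)Cl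
Why: O-carbamoylation of the sodium phenoxide is a standard acylation and installs the aryl O-carbamate, the strongest oxygen-based director for ortho metalation and the masked phenol for the later triflate.

Step 3
Reactants: 3 3,5-bis(methoxymethoxy)phenyl N,N-diethylcarbamate
Product: 5 3,5-bis(methoxymethoxy)-2-(trimethylsilyl)phenyl N,N-diethylcarbamate, via lithiated carbamate 4 (not isolated)
Conditions: s-BuLi, TMEDA, THF, −78 °C; TMSCl, −78 °C to rt
Reagents that add atoms: chlorotrimethylsilane, C[Si](C)(C)Cl
Why: Directed ortho metalation; the two equivalent C–H bonds between the carbamate and a MOM ether are activated by both groups and should be lithiated in preference to the C–H between the two MOM ethers, the diethylcarbamate resists anionic Fries migration at −78 °C, and TMSCl traps the aryllithium.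

Step 4
Reactants: 5 3,5-bis(methoxymethoxy)-2-(trimethylsilyl)phenyl N,N-diethylcarbamate; 6 prenyl bromide (1-bromo-3-methylbut-2-ene)
Product: 9 3,5-bis(methoxymethoxy)-2-(3-methylbut-2-en-1-yl)-6-(trimethylsilyl)phenyl N,N-diethylcarbamate, via aryllithium 7 (not isolated), via arylcopper 8 (not isolated)
Conditions: s-BuLi, TMEDA, THF, −78 °C; CuBr·SMe2, −78 to −40 °C; 6, −78 to 0 °C
Reagents that add atoms: none
Why: Second directed ortho metalation at the one remaining carbamate-flanked C–H (silicon blocks the other), then transmetalation to an arylcopper that no longer undergoes anionic Fries migration and should couple with prenyl bromide at its primary carbon (SN2-type allylic substitution) to give the linear prenyl group.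

Step 5
Reactants: 9 3,5-bis(methoxymethoxy)-2-(3-methylbut-2-en-1-yl)-6-(trimethylsilyl)phenyl N,N-diethylcarbamate
Product: 10 3,5-bis(methoxymethoxy)-2-(3-methylbut-2-en-1-yl)-6-(trimethylsilyl)phenol
Conditions: LiAlH4, THF, 0 °C to reflux; aq potassium sodium tartrate work-up
Reagents that add atoms: none
Why: Reductive cleavage of an aryl O-carbamate; hydride reaches the hindered carbamate carbonyl where hydroxide would not and expels the aryloxide, the MOM ethers, prenyl alkene and aryl–silicon bond are inert to LiAlH4, and the non-acidic work-up avoids protodesilylation of the electron-rich arylsilane.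

Step 6
Reactants: 10 3,5-bis(methoxymethoxy)-2-(3-methylbut-2-en-1-yl)-6-(trimethylsilyl)phenol
Product: 11 3,5-bis(methoxymethoxy)-2-(3-methylbut-2-en-1-yl)-6-(trimethylsilyl)phenyl trifluoromethanesulfonate
Conditions: NaH, THF, 0 °C; PhNTf2, 0 °C to rt
Reagents that add atoms: N-phenylbis(trifluoromethanesulfonimide), O=S(=O)(N(c1ccccc1)S(=O)(=O)C(F)(F)F)C(F)(F)F
Why: O-sulfonylation of the sodium phenoxide with the mild triflyl donor PhNTf2 generates no acid, so the MOM ethers and the protodesilylation-prone C–Si bond should survive and the o-silylaryl triflate needed as aryne precursor is obtained.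

Step 7
Reactants: 12 3-bromo-4,5-dihydroxybenzaldehyde
Product: 13 3-bromo-4,5-bis(methoxymethoxy)benzaldehyde
Conditions: MOMCl, i-Pr2NEt, CH2Cl2, 0 °C to rt
Reagents that add atoms: chloromethyl methyl ether, COCCl
Why: Standard MOM protection (O-alkylation of both catechol hydroxyls with MOMCl and an amine base), which leaves the aldehyde and the aryl bromide untouched.

Step 8
Reactants: 13 3-bromo-4,5-bis(methoxymethoxy)benzaldehyde; 14 prenylboronic acid pinacol ester
Product: 15 3,4-bis(methoxymethoxy)-5-(3-methylbut-2-en-1-yl)benzaldehyde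
Conditions: Pd(OAc)2 (2 mol %), t-BuXPhos (4 mol %), K3PO4 (aq), MeCN, 70 °C
Reagents that add atoms: none
Why: Suzuki–Miyaura allylation; zerovalent palladium inserts into the C–Br bond, the prenylboronate transmetalates, and reductive elimination from the less hindered primary σ-allyl palladium, favoured by the bulky di-tert-butylbiarylphosphine, should give the linear prenyl arene while the mild phosphate base spares the aldehyde and MOM ethers.

Step 9
Reactants: 15 3,4-bis(methoxymethoxy)-5-(3-methylbut-2-en-1-yl)benzaldehyde
Product: 16 5-(2,2-dibromoethenyl)-1,2-bis(methoxymethoxy)-3-(3-methylbut-2-en-1-yl)benzene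
Conditions: CBr4, PPh3, Et3N, CH2Cl2, 0 °C
Reagents that add atoms: carbon tetrabromide, BrC(Br)(Br)Br
Why: Corey–Fuchs dibromoolefination (Wittig reaction of the aldehyde with Ph3P=CBr2 formed in the flask), with Et3N buffering traces of HBr so that the MOM ethers and the prenyl alkene are preserved.

Step 10
Reactants: 16 5-(2,2-dibromoethenyl)-1,2-bis(methoxymethoxy)-3-(3-methylbut-2-en-1-yl)benzene
Product: 18 3-[3,4-bis(methoxymethoxy)-5-(3-methylbut-2-en-1-yl)phenyl]prop-2-ynoic acid, via lithium acetylide 17 (not isolated)
Conditions: n-BuLi (2.2 equiv), THF, −78 °C; CO2, −78 to 0 °C; cold 1 M HCl to pH 3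
Reagents that add atoms: carbon dioxide, O=C=O
Why: Second stage of the Corey–Fuchs sequence; bromine–lithium exchange, α-elimination with 1,2-shift (Fritsch–Buttenberg–Wiechell rearrangement) and deprotonation give the lithium acetylide, CO2 carboxylates it, and brief cold acidification should free the acid without touching the MOM ethers.

Step 11
Reactants: 11 3,5-bis(methoxymethoxy)-2-(3-methylbut-2-en-1-yl)-6-(trimethylsilyl)phenyl trifluoromethanesulfonate; 18 3-[3,4-bis(methoxymethoxy)-5-(3-methylbut-2-en-1-yl)phenyl]prop-2-ynoic acid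
Product: 21 2-[3,4-bis(methoxymethoxy)-5-(3-methylbut-2-en-1-yl)phenyl]-5,7-bis(methoxymethoxy)-8-(3-methylbut-2-en-1-yl)-4H-chromen-4-one, via aryne 19 (not isolated), via hydroxyaryl ynone 20 (not isolated)
Conditions: CsF (4 equiv), THF, 125 °C, sealed tube (11 in 1.5-fold excess)
Reagents that add atoms: none
Why: Fluoride removes the silyl group of 11 and triflate departs to give aryne 19, whose C8a is attacked by the carboxylate oxygen of 18; the aryl anion formed at C4a adds to the neighbouring ester carbonyl through a four-membered alkoxide that opens to the phenoxide of ynone 20, a net insertion of the aryne into the acid C–O bond that forms C8a–O1 and C4a–C4. The closest known reaction type is the fluoride-induced aryne insertion into the C–O bond of carboxylic acids giving o-hydroxyaryl ketones, which with arylpropiolic acids runs on to flavones. Ring C then closes by 6-endo-dig oxa-Michael addition of the C8a phenoxide to the aryl-bearing alkyne carbon (O1–C2), and protonation at C3 completes the pyranone. No stereocentre is created. The step needs oxygen at C8a and the acyl group at C4a rather than the reverse, and the inductively withdrawing C5 MOM-oxy group distorts the aryne so that the small oxygen nucleophile adds to the distal carbon C8a and the negative charge develops at C4a next to oxygen, which should outweigh the steric cost of the C8 prenyl group. Six-membered closure rather than five-membered (aurone) closure is favoured by the polarisation of the ynone, and an ene reaction of the aryne with the prenyl group held by a one-carbon tether is geometrically disfavoured.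

Step 12
Reactants: 21 2-[3,4-bis(methoxymethoxy)-5-(3-methylbut-2-en-1-yl)phenyl]-5,7-bis(methoxymethoxy)-8-(3-methylbut-2-en-1-yl)-4H-chromen-4-one
Product: 22 epimedokoreanin B, 2-[3,4-dihydroxy-5-(3-methylbut-2-en-1-yl)phenyl]-5,7-dihydroxy-8-(3-methylbut-2-en-1-yl)-4H-chromen-4-one
Conditions: 3 M aq HCl, MeOH, 50 °C, stopped at full conversion
Reagents that add atoms: none
Why: Acid-catalysed acetal cleavage (MOM deprotection); each methoxymethyl group is lost as an oxocarbenium ion trapped by methanol, and dilute acid at moderate temperature for a short, monitored time should leave the two prenyl groups uncyclised.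

**Compound list**

1 | phloroglucinol | Oc1cc(O)cc(O)c1 | starting material
2 | 3,5-bis(methoxymethoxy)phenol | COCOc1cc(O)cc(OCOC)c1 | intermediate
3 | 3,5-bis(methoxymethoxy)phenyl N,N-diethylcarbamate | CCN(CC)C(=O)Oc1cc(OCOC)cc(OCOC)c1 | intermediate
4 | 2-lithio-3,5-bis(methoxymethoxy)phenyl N,N-diethylcarbamate | CCN(CC)C(=O)Oc1cc(OCOC)cc(OCOC)c1[Li] | intermediate (not isolated)
5 | 3,5-bis(methoxymethoxy)-2-(trimethylsilyl)phenyl N,N-diethylcarbamate | CCN(CC)C(=O)Oc1cc(OCOC)cc(OCOC)c1[Si](C)(C)C | intermediate
6 | prenyl bromide (1-bromo-3-methylbut-2-ene) | CC(C)=CCBr | starting material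
7 | 2-lithio-3,5-bis(methoxymethoxy)-6-(trimethylsilyl)phenyl N,N-diethylcarbamate | CCN(CC)C(=O)Oc1c([Li])c(OCOC)cc(OCOC)c1[Si](C)(C)C | intermediate (not isolated)
8 | arylcopper derived from 7 | CCN(CC)C(=O)Oc1c([Cu])c(OCOC)cc(OCOC)c1[Si](C)(C)C | intermediate (not isolated)
9 | 3,5-bis(methoxymethoxy)-2-(3-methylbut-2-en-1-yl)-6-(trimethylsilyl)phenyl N,N-diethylcarbamate | CCN(CC)C(=O)Oc1c(CC=C(C)C)c(OCOC)cc(OCOC)c1[Si](C)(C)C | intermediate
10 | 3,5-bis(methoxymethoxy)-2-(3-methylbut-2-en-1-yl)-6-(trimethylsilyl)phenol | CC(C)=CCc1c(OCOC)cc(OCOC)c([Si](C)(C)C)c1O | intermediate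
11 | 3,5-bis(methoxymethoxy)-2-(3-methylbut-2-en-1-yl)-6-(trimethylsilyl)phenyl trifluoromethanesulfonate | CC(C)=CCc1c(OCOC)cc(OCOC)c([Si](C)(C)C)c1OS(=O)(=O)C(F)(F)F | intermediate
12 | 3-bromo-4,5-dihydroxybenzaldehyde | O=Cc1cc(O)c(O)c(Br)c1 | starting material
13 | 3-bromo-4,5-bis(methoxymethoxy)benzaldehyde | O=Cc1cc(Br)c(OCOC)c(OCOC)c1 | intermediate
14 | prenylboronic acid pinacol ester | CC(C)=CCB1OC(C)(C)C(C)(C)O1 | starting material
15 | 3,4-bis(methoxymethoxy)-5-(3-methylbut-2-en-1-yl)benzaldehyde | CC(C)=CCc1cc(C=O)cc(OCOC)c1OCOC | intermediate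
16 | 5-(2,2-dibromoethenyl)-1,2-bis(methoxymethoxy)-3-(3-methylbut-2-en-1-yl)benzene | CC(C)=CCc1cc(C=C(Br)Br)cc(OCOC)c1OCOC | intermediate
17 | lithium acetylide of the ring-B alkyne | CC(C)=CCc1cc(C#C[Li])cc(OCOC)c1OCOC | intermediate (not isolated)
18 | 3-[3,4-bis(methoxymethoxy)-5-(3-methylbut-2-en-1-yl)phenyl]prop-2-ynoic acid | CC(C)=CCc1cc(C#CC(=O)O)cc(OCOC)c1OCOC | intermediate
19 | 3,5-bis(methoxymethoxy)-6-(3-methylbut-2-en-1-yl)benzyne | CC(C)=CCC1=C(OCOC)C=C(OCOC)C#C1 | intermediate (not isolated)
20 | 1-[2-hydroxy-4,6-bis(methoxymethoxy)-3-(3-methylbut-2-en-1-yl)phenyl]-3-[3,4-bis(methoxymethoxy)-5-(3-methylbut-2-en-1-yl)phenyl]prop-2-yn-1-one (present as its caesium phenoxide) | CC(C)=CCc1cc(C#CC(=O)c2c(OCOC)cc(OCOC)c(CC=C(C)C)c2O)cc(OCOC)c1OCOC | intermediate (not isolated)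
21 | 2-[3,4-bis(methoxymethoxy)-5-(3-methylbut-2-en-1-yl)phenyl]-5,7-bis(methoxymethoxy)-8-(3-methylbut-2-en-1-yl)-4H-chromen-4-one | CC(C)=CCc1cc(-c2cc(=O)c3c(OCOC)cc(OCOC)c(CC=C(C)C)c3o2)cc(OCOC)c1OCOC | intermediate
22 | epimedokoreanin B | CC(C)=CCc1cc(-c2cc(=O)c3c(O)cc(O)c(CC=C(C)C)c3o2)cc(O)c1O | target

**Step count**

Total: 12 steps. Longest linear sequence: 8 steps (steps 1 to 6, then 11 and 12); the ring-B branch is steps 7 to 10.

**Steps most likely to fail, with fallbacks**

1. Step 11. The carboxylate may be arylated on oxygen without the acyl shift, may add to the aryne carbon next to the C5 oxygen, or the propiolic acid may lose CO2 at 125 °C before it is trapped. The fallback sets out from carbamate 3 and dibromoalkene 16 and rejoins the route at ynone 20, and through it at 21. Aryllithium 4, formed as in step 3, would be transmetalated with CuBr·SMe2 and allylated with prenyl bromide 6 to give 3,5-bis(methoxymethoxy)-2-(3-methylbut-2-en-1-yl)phenyl N,N-diethylcarbamate F1. LiAlH4 in THF would release 3,5-bis(methoxymethoxy)-2-(3-methylbut-2-en-1-yl)phenol F2. Magnesium-mediated ortho-formylation (MgCl2, Et3N, paraformaldehyde, MeCN, reflux) at the single free ortho position would give 2-hydroxy-4,6-bis(methoxymethoxy)-3-(3-methylbut-2-en-1-yl)benzaldehyde F3. Addition of lithium acetylide 17 (2.2 equiv, generated from 16 as in step 10) at −78 °C would give racemic 1-[2-hydroxy-4,6-bis(methoxymethoxy)-3-(3-methylbut-2-en-1-yl)phenyl]-3-[3,4-bis(methoxymethoxy)-5-(3-methylbut-2-en-1-yl)phenyl]prop-2-yn-1-ol F4. MnO2 in CH2Cl2 would oxidise F4 to ynone 20, which K2CO3 in acetone should close to 21 by the same 6-endo-dig oxa-Michael addition. In this sequence the C8a oxygen is the former carbamate oxygen from the outset, so the question of aryne regiochemistry does not arise.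

2. Step 4. The second metalation may go to the C–H between the two MOM ethers, the ortho-lithiated carbamate may undergo anionic Fries migration on warming, or the allylation may proceed with allylic transposition. The fallback sets out from carbamate 5 and rejoins at phenol 10, and brings in the prenyl group by aromatic Claisen rearrangement instead. LiAlH4 would cleave 5 to 3,5-bis(methoxymethoxy)-2-(trimethylsilyl)phenol F5. Copper-catalysed O-alkylation with 3-chloro-3-methylbut-1-yne (CuCl2 cat., DBU, MeCN, 0 °C) would give 1,5-bis(methoxymethoxy)-3-[(2-methylbut-3-yn-2-yl)oxy]-2-(trimethylsilyl)benzene F6. Semi-hydrogenation (H2, Pd/CaCO3 poisoned with Pb(OAc)2, quinoline) would give 1,5-bis(methoxymethoxy)-3-[(2-methylbut-3-en-2-yl)oxy]-2-(trimethylsilyl)benzene F7. Heating F7 in toluene at 110 °C should trigger the [3,3] shift into the only free ortho position and deliver phenol 10 directly, with the linear prenyl group fixed by the mechanism.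

3. Step 8. Reductive elimination may occur at the tertiary allyl terminus (branched coupling), or protodeboronation of the allylboronate may outrun transmetalation. The fallback sets out from aldehyde 13 and rejoins at aldehyde 15, and reverses the polarity of the coupling. The aldehyde would be masked as its dimethyl acetal, 1-bromo-5-(dimethoxymethyl)-2,3-bis(methoxymethoxy)benzene F8 (HC(OMe)3, MeOH, cat. PPTS). Bromine–lithium exchange (n-BuLi, THF, −78 °C), transmetalation with CuBr·SMe2 and allylation with prenyl bromide 6 would give 5-(dimethoxymethyl)-1,2-bis(methoxymethoxy)-3-(3-methylbut-2-en-1-yl)benzene F9. PPTS in wet acetone would then unmask aldehyde 15, since the benzylic acetal hydrolyses far faster than the MOM ethers.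

**Further compounds**

F1 | step 11 | 3,5-bis(methoxymethoxy)-2-(3-methylbut-2-en-1-yl)phenyl N,N-diethylcarbamate | CCN(CC)C(=O)Oc1cc(OCOC)cc(OCOC)c1CC=C(C)C
F2 | step 11 | 3,5-bis(methoxymethoxy)-2-(3-methylbut-2-en-1-yl)phenol | CC(C)=CCc1c(O)cc(OCOC)cc1OCOC
F3 | step 11 | 2-hydroxy-4,6-bis(methoxymethoxy)-3-(3-methylbut-2-en-1-yl)benzaldehyde | O=Cc1c(O)c(CC=C(C)C)c(OCOC)cc1OCOC
F4 | step 11 | racemic 1-[2-hydroxy-4,6-bis(methoxymethoxy)-3-(3-methylbut-2-en-1-yl)phenyl]-3-[3,4-bis(methoxymethoxy)-5-(3-methylbut-2-en-1-yl)phenyl]prop-2-yn-1-ol | CC(C)=CCc1cc(C#CC(O)c2c(O)c(CC=C(C)C)c(OCOC)cc2OCOC)cc(OCOC)c1OCOC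
F5 | step 4 | 3,5-bis(methoxymethoxy)-2-(trimethylsilyl)phenol | Oc1cc(OCOC)cc(OCOC)c1[Si](C)(C)C
F6 | step 4 | 1,5-bis(methoxymethoxy)-3-[(2-methylbut-3-yn-2-yl)oxy]-2-(trimethylsilyl)benzene | C#CC(C)(C)Oc1cc(OCOC)cc(OCOC)c1[Si](C)(C)C
F7 | step 4 | 1,5-bis(methoxymethoxy)-3-[(2-methylbut-3-en-2-yl)oxy]-2-(trimethylsilyl)benzene | C=CC(C)(C)Oc1cc(OCOC)cc(OCOC)c1[Si](C)(C)C
F8 | step 8 | 1-bromo-5-(dimethoxymethyl)-2,3-bis(methoxymethoxy)benzene | COC(OC)c1cc(Br)c(OCOC)c(OCOC)c1
F9 | step 8 | 5-(dimethoxymethyl)-1,2-bis(methoxymethoxy)-3-(3-methylbut-2-en-1-yl)benzene | COC(OC)c1cc(CC=C(C)C)c(OCOC)c(OCOC)c1
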